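**Plan**
1. Cuts: first C1=CH2, back to the C1 ketone. Then the key cut inside ring B (C6–C11). The CHBr carbon C10 stands between the quaternary C9 (CH3, Cl) and the CH2 group C11, so H on C11 and Cl on C9 are the two ends of HCl added across a former C9–C11 bond. Removing HCl contracts ring B to the five-membered ring C6-C7-C8-C9-C11 bridged by C10, an exo-6-bromo-5-methylbicyclo[3.1.0]hexane.
2. Further cuts: C5–C6 (ring A, bromonium ion onto a silyl enol ether), C1–C6 (acyl union of two fragments), and C11–C9 plus C11–C10 (carbene addition to an E vinyl bromide).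
3. Forward order: the five-membered ring and the cyclopropane form together, the C1–C5 chain is joined, and ring A closes on C6 to give the spiro centre. The five-membered ring is then enlarged to ring B by strain-releasing HCl opening, and methylenation ends the route.
4. Stereochemistry: C10 comes from the alkene geometry (stereospecific cyclopropanation) and the Cu(MeCN)4PF6–bis(oxazoline) catalyst. C4 comes from catalytic asymmetric bromolactonisation. C6 comes from the convex face of the bicycle together with a chair closure. C9 comes from entry of chloride anti to the C10 bromine.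

Key step: step 12

Remark: atom numbers follow the spiro[5.5]undecane frame of the target (C1 bears =CH2, C4 Br, C5 Me2, C6 spiro, C9 Me/Cl, C10 Br; ring A = C1–C6, ring B = C6–C11); compounds 1 and 11 are taken as catalogue compounds, and the antipode of each chiral catalyst (steps 4 and 7) is taken to be the one that gives the configuration drawn.

Step 1
Reactants: 1 pent-4-yn-1-ol
Product: 3 (E)-5-bromo-4-methylpent-4-en-1-ol, via alkenylalane 2 (not isolated)
Conditions: AlMe3 (3 equiv), Cp2ZrCl2 (0.25 equiv), CH2Cl2, 0 °C to rt; then N-bromosuccinimide, THF, −30 °C; aq. work-up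
Reagents that add atoms: trimethylaluminium, C[Al](C)C; N-bromosuccinimide, O=C1CCC(=O)N1Br
Why: Negishi carboalumination adds CH3 and Al syn and regioselectively to the terminal alkyne, and bromination of the C–Al bond goes with retention, so Br should end up cis to the new methyl group (E alkene), the geometry that later fixes C10.

Step 2
Reactants: 3 (E)-5-bromo-4-methylpent-4-en-1-ol
Product: 4 (E)-5-bromo-4-methylpent-4-enoic acid
Conditions: TEMPO (0.2 equiv), PhI(OAc)2 (2.5 equiv), MeCN–H2O 1:1, rt
Reagents that add atoms: water, O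
Why: The oxoammonium (TEMPO) oxidation takes the primary alcohol through the aldehyde hydrate to the acid and leaves the vinyl bromide and its geometry untouched.

Step 3
Reactants: 4 (E)-5-bromo-4-methylpent-4-enoic acid
Product: 6 (E)-6-bromo-1-diazo-5-methylhex-5-en-2-one, via acid chloride 5 (not isolated)
Conditions: (COCl)2, DMF (cat.), CH2Cl2, 0 °C to rt, evaporate; CH2N2 (3 equiv), Et2O, 0 °C
Reagents that add atoms: diazomethane, C=[N+]=[N-]; oxalyl chloride, O=C(Cl)C(=O)Cl (chlorine of 5 only)
Why: Acylation of diazomethane by an acid chloride (first half of the Arndt–Eistert sequence) gives the terminal α-diazoketone, with a second equivalent of diazomethane taking up the HCl.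

Step 4
Reactants: 6 (E)-6-bromo-1-diazo-5-methylhex-5-en-2-one
Product: 7 (1S,5S,6S)-6-bromo-5-methylbicyclo[3.1.0]hexan-2-one
Conditions: Cu(MeCN)4PF6 (5 mol %), 2,2'-(propane-2,2-diyl)bis[(4S)-4-tert-butyl-4,5-dihydro-1,3-oxazole] (6 mol %), CH2Cl2, slow addition of 6, rt
Reagents that add atoms: none
Why: Catalytic asymmetric intramolecular cyclopropanation of an alkenyl diazoketone joins the carbene carbon C11 to C9 and C10 and closes the five-membered ring; the addition is stereospecific, so the E alkene places Br exo (cis to CH3), and the C2-symmetric ligand selects the alkene face and so fixes C9, C10 and C11 absolutely.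

Step 5
Reactants: 7 (1S,5S,6S)-6-bromo-5-methylbicyclo[3.1.0]hexan-2-one
Product: 9 (1S,5S,6S)-6-bromo-5-methylbicyclo[3.1.0]hex-2-en-2-yl trifluoromethanesulfonate, via lithium enolate 8 (not isolated)
Conditions: LiN(SiMe3)2, THF, −78 °C; PhNTf2, −78 to 0 °C
Reagents that add atoms: N-phenylbis(trifluoromethanesulfonimide), O=S(=O)(N(c1ccccc1)S(=O)(=O)C(F)(F)F)C(F)(F)F; LiN(SiMe3)2, [Li]N([Si](C)(C)C)[Si](C)(C)C (lithium of 8 only)
Why: Enolate O-triflation; deprotonation can only occur at C7, because an enolate toward the cyclopropane bridgehead C11 would be prohibitively strained, so a single enol triflate should form.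

Step 6
Reactants: 9 (1S,5S,6S)-6-bromo-5-methylbicyclo[3.1.0]hex-2-en-2-yl trifluoromethanesulfonate
Product: 10 [(1R,5S,6S)-6-bromo-5-methylbicyclo[3.1.0]hex-2-en-2-yl]trimethylstannane
Conditions: Me3SnSnMe3 (1.1 equiv), Pd(PPh3)4 (5 mol %), LiCl (6 equiv), THF, 60 °C
Reagents that add atoms: hexamethylditin, C[Sn](C)(C)[Sn](C)(C)C
Why: Pd(PPh3)4-catalysed stannylation of an enol triflate (Stille-type coupling, LiCl-assisted) should be far faster than insertion into the cyclopropyl C–Br bond, and no stereocentre is touched.

Step 7
Reactants: 11 5-methylhex-4-enoic acid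
Product: 12 (5S)-5-bromo-6,6-dimethyloxan-2-one
Conditions: N-bromosuccinimide (1.1 equiv), cinchona-derived amino-thiocarbamate catalyst (10 mol %), CHCl3–toluene, −78 °C
Reagents that add atoms: N-bromosuccinimide, O=C1CCC(=O)N1Br
Why: Catalytic asymmetric bromolactonisation; the carboxylate opens the catalyst-bound bromonium ion at the tertiary carbon (Markovnikov, 6-endo), and catalyst control of the alkene face sets the C–Br centre that becomes C4 (S).

Step 8
Reactants: 12 (5S)-5-bromo-6,6-dimethyloxan-2-one
Product: 13 (4S)-4-bromo-5-chloro-5-methylhexanoyl chloride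
Conditions: SOCl2 (5 equiv), ZnCl2 (10 mol %), 50 °C; evaporate
Reagents that add atoms: thionyl chloride, O=S(Cl)Cl
Why: The classical ZnCl2-assisted conversion of a lactone into a chloro acyl chloride cleaves the tertiary alkyl–oxygen bond through the bromine-bridged cation, so C5 takes up chloride while C4 keeps its configuration.

Step 9
Reactants: 10 [(1R,5S,6S)-6-bromo-5-methylbicyclo[3.1.0]hex-2-en-2-yl]trimethylstannane; 13 (4S)-4-bromo-5-chloro-5-methylhexanoyl chloride
Product: 14 (4S)-4-bromo-1-[(1R,5S,6S)-6-bromo-5-methylbicyclo[3.1.0]hex-2-en-2-yl]-5-chloro-5-methylhexan-1-one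
Conditions: Pd2(dba)3 (2.5 mol %), P(2-furyl)3 (10 mol %), THF, 50 °C
Reagents that add atoms: none
Why: Stille acylation of a vinylstannane by an acid chloride is neutral and selective for the acyl C–Cl bond, so the tertiary chloride, the secondary bromide and the cyclopropyl bromide should survive the union that forms C1–C6.

Step 10
Reactants: 14 (4S)-4-bromo-1-[(1R,5S,6S)-6-bromo-5-methylbicyclo[3.1.0]hex-2-en-2-yl]-5-chloro-5-methylhexan-1-one
Product: 15 {[(1E,4S)-4-bromo-1-[(1R,5S,6S)-6-bromo-5-methylbicyclo[3.1.0]hexan-2-ylidene]-5-chloro-5-methylhexyl]oxy}triethylsilane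
Conditions: Et3SiH (1.5 equiv), RhCl(PPh3)3 (1 mol %), toluene, 50 °C
Reagents that add atoms: triethylsilane, CC[SiH](CC)CC
Why: RhCl(PPh3)3-catalysed 1,4-hydrosilylation of an enone by a monohydrosilane delivers Si to O and H to C7 through the s-cis conformer, which should give regiospecifically the tetrasubstituted silyl enol ether with O cis to C7 and C2 cis to C11 (E isomer).

Step 11
Reactants: 15 {[(1E,4S)-4-bromo-1-[(1R,5S,6S)-6-bromo-5-methylbicyclo[3.1.0]hexan-2-ylidene]-5-chloro-5-methylhexyl]oxy}triethylsilane
Product: 16 (1R,2R,5S,5'S,6S)-5',6-dibromo-5,6',6'-trimethylspiro[bicyclo[3.1.0]hexane-2,1'-cyclohexan]-2'-one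
Conditions: TiCl4 (1.1 equiv), 2,6-di-tert-butylpyridine (0.2 equiv), CH2Cl2, −78 to −40 °C; aq. NaHCO3
Reagents that add atoms: none
Why: Lewis-acid-mediated α-tert-alkylation of a silyl enol ether run intramolecularly; TiCl4 ionises the tertiary C5–Cl bond with participation of the C4 bromine (C4 retained), C6 attacks C5 anti to the bridging Br in a 6-(enolendo)-exo-tet closure through a chair with Br equatorial, and the spiro centre C6 is set because the E enol ether puts C7 equatorial and C11 axial and because C5 can reach only the face of the bicycle opposite to the cyclopropane, two demands met by the same transition state.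

Step 12
Reactants: 16 (1R,2R,5S,5'S,6S)-5',6-dibromo-5,6',6'-trimethylspiro[bicyclo[3.1.0]hexane-2,1'-cyclohexan]-2'-one
Product: 18 (4S,6R,9S,10S)-4,10-dibromo-9-chloro-5,5,9-trimethylspiro[5.5]undecan-1-one, via bromonium chloride 17 (not isolated)
Conditions: HCl (g, saturated), (CF3)2CHOH–CH2Cl2 1:1, 0 °C to rt
Reagents that add atoms: hydrogen chloride, Cl
Why: Proposed new method: HCl, made a stronger and less nucleophilic acid by the hydrogen-bond-donor solvent, should protonate the inner cyclopropane bond C9–C11 at C11 so that the bond breaks toward the tertiary, methyl-bearing C9, and the strain of the bicyclo[3.1.0]hexane is released as the five-membered ring C6-C7-C8-C9-C11 takes in C10 and becomes the six-membered ring B. The closest known reaction types are the Markovnikov hydrochlorination of alkylcyclopropanes and the acid opening of thujane-type bicyclo[3.1.0]hexanes to p-menthane derivatives, neither of which has been shown on a bromocyclopropane. No ring is closed in this step: a three-membered ring is opened, and the one-carbon enlargement from five to six atoms follows from the choice of the inner bond. The only new stereocentre, C9, is controlled by C10: the bromine bridges the cationic C9 on the side that C11 has left (17) and chloride enters anti to it, a concerted backside attack of chloride on C9 gives the same (S) centre, and C4, C6 and C10 are not touched. The step needs inner-bond instead of outer-bond cleavage, which is secured because proton attack at C10 is disfavoured by the electron-withdrawing bromine on that carbon, because a halogen substituent weakens the distal C9–C11 bond, because this is the most alkylated and most electron-rich edge, and because its cleavage leaves a cyclohexane and not a cyclopentane. It also needs the C–Br bonds to stay: the exo bromide cannot ionise by the disrotatory cyclopropyl-to-allyl opening within a six-membered ring, the neopentyl C4–Br bond and the ketone are inert to HCl, and any alkene or C1-oxygen-bridged oxocarbenium ion formed from 17 returns to 17 under excess HCl.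

Step 13
Reactants: 18 (4S,6R,9S,10S)-4,10-dibromo-9-chloro-5,5,9-trimethylspiro[5.5]undecan-1-one
Product: 19 target
Conditions: Cp2TiMe2 (3 equiv), toluene, 70 °C, dark
Reagents that add atoms: dimethyltitanocene Cp2TiMe2, [CH3-].[CH3-].[Ti+4].c1cc[cH-]c1.c1cc[cH-]c1
Why: Petasis methylenation; the thermally formed Cp2Ti=CH2 is small and non-basic, so the hindered, enolisable C1 ketone should be converted into C1=CH2 without base-induced elimination or 1,3-elimination of the halides, and no stereocentre is touched.

**Compound list**
1 | pent-4-yn-1-ol | C#CCCCO | starting material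
2 | dimethylaluminium (E)-5-(dimethylalumanyl)-4-methylpent-4-en-1-olate | C[Al](C)OCCC/C(C)=C/[Al](C)C | intermediate
3 | (E)-5-bromo-4-methylpent-4-en-1-ol | OCCC/C(C)=C/Br | intermediate
4 | (E)-5-bromo-4-methylpent-4-enoic acid | OC(=O)CC/C(C)=C/Br | intermediate
5 | (E)-5-bromo-4-methylpent-4-enoyl chloride | ClC(=O)CC/C(C)=C/Br | intermediate
6 | (E)-6-bromo-1-diazo-5-methylhex-5-en-2-one | [N-]=[N+]=CC(=O)CC/C(C)=C/Br | intermediate
7 | (1S,5S,6S)-6-bromo-5-methylbicyclo[3.1.0]hexan-2-one (Br exo) | O=C1CC[C@]2(C)[C@@H](Br)[C@H]12 | intermediate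
8 | lithium (1S,5S,6S)-6-bromo-5-methylbicyclo[3.1.0]hex-2-en-2-olate | [Li]OC1=CC[C@]2(C)[C@@H](Br)[C@H]12 | intermediate
9 | (1S,5S,6S)-6-bromo-5-methylbicyclo[3.1.0]hex-2-en-2-yl trifluoromethanesulfonate | O=S(=O)(OC1=CC[C@]2(C)[C@@H](Br)[C@H]12)C(F)(F)F | intermediate
10 | [(1R,5S,6S)-6-bromo-5-methylbicyclo[3.1.0]hex-2-en-2-yl]trimethylstannane | C[Sn](C)(C)C1=CC[C@]2(C)[C@@H](Br)[C@H]12 | intermediate
11 | 5-methylhex-4-enoic acid | CC(C)=CCCC(=O)O | starting material
12 | (5S)-5-bromo-6,6-dimethyloxan-2-one | O=C1CC[C@H](Br)C(C)(C)O1 | intermediate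
13 | (4S)-4-bromo-5-chloro-5-methylhexanoyl chloride | O=C(Cl)CC[C@H](Br)C(C)(C)Cl | intermediate
14 | (4S)-4-bromo-1-[(1R,5S,6S)-6-bromo-5-methylbicyclo[3.1.0]hex-2-en-2-yl]-5-chloro-5-methylhexan-1-one | O=C(CC[C@H](Br)C(C)(C)Cl)C1=CC[C@]2(C)[C@@H](Br)[C@H]12 | intermediate
15 | {[(1E,4S)-4-bromo-1-[(1R,5S,6S)-6-bromo-5-methylbicyclo[3.1.0]hexan-2-ylidene]-5-chloro-5-methylhexyl]oxy}triethylsilane | CC[Si](CC)(CC)O/C(CC[C@H](Br)C(C)(C)Cl)=C1\CC[C@]2(C)[C@@H](Br)[C@H]12 | intermediate
16 | (1R,2R,5S,5'S,6S)-5',6-dibromo-5,6',6'-trimethylspiro[bicyclo[3.1.0]hexane-2,1'-cyclohexan]-2'-one | O=C1CC[C@H](Br)C(C)(C)[C@]12CC[C@]3(C)[C@@H](Br)[C@H]23 | intermediate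
17 | C9,C10-bridged bromonium chloride of the ring-enlarged ketone | O=C1CC[C@H](Br)C(C)(C)[C@]12CC[C@@]3(C)[Br+][C@H]3C2.[Cl-] | intermediate
18 | (4S,6R,9S,10S)-4,10-dibromo-9-chloro-5,5,9-trimethylspiro[5.5]undecan-1-one | O=C1CC[C@H](Br)C(C)(C)[C@]12CC[C@](C)(Cl)[C@@H](Br)C2 | intermediate
19 | (4S,6S,9S,10S)-4,10-dibromo-9-chloro-5,5,9-trimethyl-1-methylidenespiro[5.5]undecane | C=C1CC[C@H](Br)C(C)(C)[C@]12CC[C@](C)(Cl)[C@@H](Br)C2 | target

Total step count: 13. Longest linear sequence: 11 (steps 1–6 and 9–13).

**Steps most likely to fail**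

Step 12. The inner cyclopropane bond may stay unprotonated next to the crowded spiro centre, or the opening may take the outer C9–C10 bond (wrong regiochemistry of opening).
- The fallback sets out from 7 and comes back at 18. It moves the ring enlargement to the stage where the C6 carbonyl group is conjugated with the cyclopropane.
- The known acid-promoted homoconjugate addition of HCl to a cyclopropyl ketone has chloride attacking the tertiary C9 with inversion, followed by tautomerisation of the enol. It should give (3S,4S)-3-bromo-4-chloro-4-methylcyclohexan-1-one F1, which is kept cold and acidic because it is a β-bromo ketone.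
- Tf2O with 2,6-di-tert-butyl-4-methylpyridine gives (4S,5S)-5-bromo-4-chloro-4-methylcyclohex-1-en-1-yl trifluoromethanesulfonate F2; the regioisomer toward C11 is removed by chromatography.
- The reactions of steps 6, 9, 10 and 11 are then run in the six-membered series. They pass through [(4S,5S)-5-bromo-4-chloro-4-methylcyclohex-1-en-1-yl]trimethylstannane F3, the enone (4S)-4-bromo-1-[(4S,5S)-5-bromo-4-chloro-4-methylcyclohex-1-en-1-yl]-5-chloro-5-methylhexan-1-one F4 and its (E)-triethylsilyl enol ether F5.
- TiCl4 closure of F5 gives 18, the spiro centre then being set by the enol ether geometry and the chair closure alone.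

Step 11. O-alkylation or protodesilylation may outrun bond formation between two fully substituted carbons, or the tertiary chloride may lose HCl.
- The fallback sets out from 15 and comes back at 16.
- Mild aqueous acid (citric acid, THF–H2O) gives the saturated ketone (4S)-4-bromo-1-[(1R,5S,6S)-6-bromo-5-methylbicyclo[3.1.0]hexan-2-yl]-5-chloro-5-methylhexan-1-one F6, either epimer at the acyl-bearing carbon.
- F6 is solvolysed in (CF3)2CHOH, the known ionisation of a vicinal bromochloride to a configurationally stable bromonium ion for cation–olefin cyclisation.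
- Capture by the carbonyl oxygen is reversible in this medium, whereas capture by the enol carbon C6 is not, so the material should drain to 16 under thermodynamic control.

Step 13. The carbonyl group flanked by the spiro centre may not react, or heating may cause loss of hydrogen halide.
- The fallback sets out from 18 and comes back at 19, and uses a Peterson olefination instead.
- Me3SiCH2Li with CeCl3 (THF, −78 °C), a reagent of low basicity, adds to give (4S,6R,9S,10S)-4,10-dibromo-9-chloro-5,5,9-trimethyl-1-[(trimethylsilyl)methyl]spiro[5.5]undecan-1-ol F7, either C1 epimer.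
- HF·pyridine in MeCN at 0 °C then brings about the acid-type elimination to 19.

**Further compounds**
F1 | step 12 | (3S,4S)-3-bromo-4-chloro-4-methylcyclohexan-1-one | O=C1CC[C@](C)(Cl)[C@@H](Br)C1
F2 | step 12 | (4S,5S)-5-bromo-4-chloro-4-methylcyclohex-1-en-1-yl trifluoromethanesulfonate | O=S(=O)(OC1=CC[C@](C)(Cl)[C@@H](Br)C1)C(F)(F)F
F3 | step 12 | [(4S,5S)-5-bromo-4-chloro-4-methylcyclohex-1-en-1-yl]trimethylstannane | C[Sn](C)(C)C1=CC[C@](C)(Cl)[C@@H](Br)C1
F4 | step 12 | (4S)-4-bromo-1-[(4S,5S)-5-bromo-4-chloro-4-methylcyclohex-1-en-1-yl]-5-chloro-5-methylhexan-1-one | O=C(CC[C@H](Br)C(C)(C)Cl)C1=CC[C@](C)(Cl)[C@@H](Br)C1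
F5 | step 12 | (E)-triethylsilyl enol ether of the 1,4-reduced F4 (O cis to C7) | CC[Si](CC)(CC)O/C(CC[C@H](Br)C(C)(C)Cl)=C1\CC[C@](C)(Cl)[C@@H](Br)C1
F6 | step 11 | (4S)-4-bromo-1-[(1R,5S,6S)-6-bromo-5-methylbicyclo[3.1.0]hexan-2-yl]-5-chloro-5-methylhexan-1-one | O=C(CC[C@H](Br)C(C)(C)Cl)C1CC[C@]2(C)[C@@H](Br)[C@H]12
F7 | step 13 | (4S,6R,9S,10S)-4,10-dibromo-9-chloro-5,5,9-trimethyl-1-[(trimethylsilyl)methyl]spiro[5.5]undecan-1-ol | C[Si](C)(C)CC1(O)CC[C@H](Br)C(C)(C)[C@]12CC[C@](C)(Cl)[C@@H](Br)C2
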